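Compare the two substrates at one moment, then ask how that comparison drifts.

| flask | left-handed substrate | right-handed substrate | reagent | free catalyst | added ligand | remark | time |
|---|---|---|---|---|---|---|---|
| north | 41 mM | 41 mM | 0.80 equiv | 8.4 mol% | 5.2 mM | run made earlier |  |
| south-west | 41 mM | 41 mM | 2 equiv | 8.4 mol% | 5.2 mM | run made earlier |  |
| Tuesday's | 41 mM | 41 mM | 1.00 equiv | 8.4 mol% | 5.2 mM |  | 30 h |
| Saturday's | 41 mM | 41 mM | 3.00 equiv | 8.4 mol% | 5.2 mM |  | 30 h |

- which of the two ends with the higher excess of left-handed product over right-handed product in the product ("neither" if they lie within 2 percentage points) (Tuesday's / Saturday's / neither)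
- excess of left-handed product over right-handed product in the product at the end, Tuesday's
- excess of left-handed product over right-handed product in the product at the end, Saturday's

- free catalyst is single-handed; left-handed substrate and right-handed substrate are mirror images of each other, charged as a racemate, each of them at the stated concentration
- what was read earlier has a scatter of 0.5 percentage points, one standard deviation
- steps that have been proposed: reagent + free catalyst + left-handed substrate -> free catalyst + left-handed product; reagent + free catalyst + right-handed substrate -> free catalyst + right-handed product; free catalyst + added ligand <-> idle complex; 2 reagent -> self-condensation product; reagent + free catalyst -> spent catalyst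
- an excess is below zero if the other one leads

| run | time / h | left-handed product / % | right-handed product / % | left-handed substrate / % |
|---|---|---|---|---|
| north | 5.00 | 22.2 | 9.6 | 27.3 |
| north | 10.0 | 21.6 | 9.1 | 27.8 |
| north | 15.0 | 22.3 | 9.3 | 28.0 |
| north | 20.0 | 21.7 | 9.0 | 27.8 |
| south-west | 2.50 | 36.9 | 18.5 | 11.7 |
| south-west | 8.00 | 38.4 | 19.1 | 12.3 |
| south-west | 15.0 | 37.4 | 18.6 | 12.1 |
| south-west | 20.0 | 37.2 | 19.7 | 12.2 |

(scatter of a reading: 0.5 percentage points)

Down each table the rows scatter about one value, so north has stopped by 5.00 h and south-west by 2.50 h. South-west, with 2 equiv of reagent, ends with less left-handed substrate in its last row, 12.2 % against 27.8 %, than north with 0.80 equiv, so I read reagent as the limiting reagent.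

Both proposed product steps take reagent and free catalyst, so these cancel in the ratio of the two rates, which leaves a constant s times c(left-handed substrate)/c(right-handed substrate).

Each substrate's charge is 0.5 of the total. I get the fraction of left-handed substrate left from its column, and that of right-handed substrate from its charge minus right-handed product. I call X the negative logarithm of the right-handed fraction. Averaging the rows, north gives X = 0.205 and south-west gives 0.477. The left-handed logarithm over X then reads 2.88 and 2.98. I carry their mean, the selectivity factor s = 2.93, the ratio of the two substrates' log extents. Since s exceeds unity, left-handed substrate goes faster at the start, where the two concentrations are equal, c(left-handed substrate)/c(right-handed substrate) falls from there, and later product carries less excess.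

I run a straight line through the two X against reagent. Tuesday's gets X = 0.250 and Saturday's 0.704. X and s give the two fractions converted, and their difference over their sum is the excess: 40.3 % for Tuesday's, higher than 26.7 % for Saturday's.

The forecast says Tuesday's, with 39.5 % and 28 %: “The excess falls with conversion”. Its figures are not mine, though the order is.

The flask gives Tuesday's, with 40.6 % for Tuesday's and 27.7 % for Saturday's, the order of the forecast.

    reagent + free catalyst + left-handed substrate → free catalyst + left-handed product (k = 68000 /M²/h)
    reagent + free catalyst + right-handed substrate → free catalyst + right-handed product (k = 23000 /M²/h)
    free catalyst + added ligand ⇌ idle complex, settled at all times (K = 72.0 /M)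
    2 reagent → self-condensation product (k = 77.0 /M/h)
    reagent + free catalyst → spent catalyst (k = 7.50 /M/h)

Tuesday's holds reagent at 0 % of its charge at 30.0 h, with 48 % of left-handed and 78 % of right-handed substrate left, so s reads 2.95 there. For a neighbour of Tuesday's charged with 1.70 equiv of reagent, my line gives X = 0.409, and with s that gives an estimated excess of 35.1 %. That neighbour ends at an excess of 35.3 %.

(Readings and results are simulated with made-up constants, noise included.)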